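**Plan**
- Cuts: the bridge bond CH2–C8 of the 6-methyl half (Friedel–Crafts through an ortho-quinone methide). Both halves then go back to one chroman ester 9. In 9 the pyran bond C3–C4 is cut and a nitrogen is put between the two carbons, which gives the seven-membered 1,4-benzoxazepine 7. 7 is cut at N4–C5 (Mannich) and O1–C2 (Mitsunobu).
- Forward: symmetric benzoate 2 → aryl ether 5 → seven-membered O,N ring 7 → loss of N2 contracts it to the pyran ring (9) → branch a: methyl at C6, ester off (15); branch b: ester to CH2OH (16) → union of 16 and 15.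
- Feature used: ring A is a phloroglucinol ring. The carbon that becomes C4 is benzylic to C4a, which has oxygen on both ortho carbons (C5, C8a) and on the para carbon (C7). The C–N bond at that carbon therefore breaks easily and the carbon radical is stabilised, and the same donors let N4–C5 form by a phenolic Mannich closure.
- Regiochemistry: the two OH and the two ring CH of 2 are equivalent. The ester at C8 blocks that carbon; it becomes the bridge CH2 in one half and is removed in the other. Every substitution therefore has one site only.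
- Stereochemistry: both C2 centres come from (S)-2-amino-1-phenylethanol by one Mitsunobu inversion; C2 is a spectator afterwards.

Key step: step 5

Remark: the descriptor at the phenyl-bearing carbon is R in 5 to 8 and S from 9 on. The geometry is the same; only the CIP rank changes, because CH2N outranks phenyl and CH2C does not.

Step 1
Reactants: 1 methyl 2,4,6-trihydroxybenzoate
Product: 2 methyl 2,6-dihydroxy-4-methoxybenzoate
Conditions: Me2SO4 (1.0 equiv), K2CO3 (1.0 equiv), acetone, 0 °C to rt
Reagents that add atoms: dimethyl sulfate, COS(=O)(=O)OC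
Why: Williamson O-methylation should take the 4-OH, the most acidic phenol and the only one not held in a hydrogen bond to the ester, and the hard electrophile disfavours C-methylation.

Step 2
Reactants: 3 (S)-2-amino-1-phenylethanol
Product: 4 tert-butyl N-[(2S)-2-hydroxy-2-phenylethyl]carbamate
Conditions: Boc2O (1.05 equiv), THF, rt
Reagents that add atoms: di-tert-butyl dicarbonate, CC(C)(C)OC(=O)OC(=O)OC(C)(C)C
Why: Carbamate formation at the more nucleophilic amine leaves the secondary alcohol and its stereocentre untouched.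

Step 3
Reactants: 2 methyl 2,6-dihydroxy-4-methoxybenzoate; 4 tert-butyl N-[(2S)-2-hydroxy-2-phenylethyl]carbamate
Product: 5 methyl 2-[(1R)-2-[(tert-butoxycarbonyl)amino]-1-phenylethoxy]-6-hydroxy-4-methoxybenzoate
Conditions: PPh3, DIAD, THF, 0 °C to rt; 2 in excess (1.5 equiv)
Reagents that add atoms: none
Why: Mitsunobu etherification of one of the two equivalent phenols of 2 goes by SN2 at the benzylic carbinol carbon, so the (S)-alcohol should give the (R)-ether, which has the geometry of C2 of the target.

Step 4
Reactants: 5 methyl 2-[(1R)-2-[(tert-butoxycarbonyl)amino]-1-phenylethoxy]-6-hydroxy-4-methoxybenzoate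
Product: 7 methyl (2R)-8-hydroxy-6-methoxy-2-phenyl-2,3,4,5-tetrahydro-1,4-benzoxazepine-9-carboxylate, via primary amine 6 (not isolated)
Conditions: HCl (4 M in dioxane), 0 °C to rt; evaporate; then CH2O (37% aq., 1.0 equiv), NaOAc (1.1 equiv), MeOH, 0.02 M, 40 °C
Reagents that add atoms: formaldehyde, C=O
Why: After acidolysis of the carbamate, a phenolic Pictet–Spengler (intramolecular Mannich) closure should take place, in which the N-methyleneiminium ion attacks the only ring carbon within reach, ortho to the ether oxygen and to OMe and para to the free OH.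

Step 5
Reactants: 7 methyl (2R)-8-hydroxy-6-methoxy-2-phenyl-2,3,4,5-tetrahydro-1,4-benzoxazepine-9-carboxylate
Product: 9 methyl (2S)-7-hydroxy-5-methoxy-2-phenyl-3,4-dihydro-2H-chromene-8-carboxylate, via isodiazene 8 (not isolated)
Conditions: N-(benzyloxy)-N-(pivaloyloxy)-4-(trifluoromethyl)benzamide (1.5 equiv), THF, 45 °C
Reagents that add atoms: none
Why: The secondary amine of 7 attacks the amide nitrogen of the anomeric amide and displaces pivalate, the N–N intermediate loses benzyl 4-(trifluoromethyl)benzoate to give isodiazene 8, and 8 extrudes N2 by C–N homolysis to a short-lived singlet biradical (the benzylic carbon on ring A and the primary carbon next to C2) that recombines to the C3–C4 bond. The closest known reaction type is nitrogen deletion of secondary benzylic amines through isodiazenes, which is established for acyclic amines and for ring contraction of cyclic ones. The pyran ring is closed by radical–radical recombination of the two carbons that were bound to N4, so the seven-membered 1,4-benzoxazepine contracts by one atom to the six-membered ring. No stereocentre is formed; C2 carries no radical and should keep its configuration because cage recombination outruns β-scission of the C2–O1 bond. The step needs amination at nitrogen only and recombination in preference to disproportionation or ionic fragmentation: N4 is the only basic nitrogen, and the benzylic radical is stabilised by ring A with OMe ortho and OH para.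

Step 6
Reactants: 9 methyl (2S)-7-hydroxy-5-methoxy-2-phenyl-3,4-dihydro-2H-chromene-8-carboxylate
Product: 10 methyl (2S)-6-[(dimethylamino)methyl]-7-hydroxy-5-methoxy-2-phenyl-3,4-dihydro-2H-chromene-8-carboxylate
Conditions: Me2NH (40% aq.), CH2O (37% aq.), EtOH, rt to 50 °C
Reagents that add atoms: formaldehyde, C=O; dimethylamine, CNC
Why: Phenolic Mannich aminomethylation must go to C6, the only unsubstituted ring carbon, because C8 is blocked by the ester.

Step 7
Reactants: 10 methyl (2S)-6-[(dimethylamino)methyl]-7-hydroxy-5-methoxy-2-phenyl-3,4-dihydro-2H-chromene-8-carboxylate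
Product: 13 methyl (2S)-7-hydroxy-5-methoxy-6-methyl-2-phenyl-3,4-dihydro-2H-chromene-8-carboxylate, via methiodide 11 (not isolated), via ortho-quinone methide 12 (not isolated)
Conditions: MeI (1.2 equiv), THF, rt; then NaBH4 (3 equiv), EtOH, 0 °C to rt
Reagents that add atoms: none
Why: Quaternisation makes a leaving group that the phenoxide expels to give ortho-quinone methide 12, and 1,4-addition of hydride should turn the aminomethyl group into the C6 methyl group while the hindered ester survives.

Step 8
Reactants: 13 methyl (2S)-7-hydroxy-5-methoxy-6-methyl-2-phenyl-3,4-dihydro-2H-chromene-8-carboxylate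
Product: 15 (2S)-5-methoxy-6-methyl-2-phenyl-3,4-dihydro-2H-chromen-7-ol, via carboxylic acid 14 (not isolated)
Conditions: KOH, DMSO/H2O, 100 °C; then HCl (2 M) to pH 2, 60 °C
Reagents that add atoms: none
Why: Saponification followed by acid-promoted protodecarboxylation (ipso protonation of an acid flanked by O1 and OH and para to OMe) should remove the blocking group and free C8.

Step 9
Reactants: 9 methyl (2S)-7-hydroxy-5-methoxy-2-phenyl-3,4-dihydro-2H-chromene-8-carboxylate
Product: 16 (2S)-8-(hydroxymethyl)-5-methoxy-2-phenyl-3,4-dihydro-2H-chromen-7-ol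
Conditions: LiAlH4, THF, 0 °C; aq. KNaC4H4O6 work-up; used crude
Reagents that add atoms: none
Why: Hydride reduction of the salicylate-type ester to the ortho-hydroxybenzyl alcohol turns the former blocking group into the future bridge carbon.

Step 10
Reactants: 16 (2S)-8-(hydroxymethyl)-5-methoxy-2-phenyl-3,4-dihydro-2H-chromen-7-ol; 15 (2S)-5-methoxy-6-methyl-2-phenyl-3,4-dihydro-2H-chromen-7-ol
Product: 18 (2S)-8-{[(2S)-7-hydroxy-5-methoxy-6-methyl-2-phenyl-3,4-dihydro-2H-chromen-8-yl]methyl}-5-methoxy-2-phenyl-3,4-dihydro-2H-chromen-7-ol, via ortho-quinone methide 17 (not isolated)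
Conditions: 15 (2.5 equiv), camphorsulfonic acid (5 mol %), CH2Cl2, −20 to 0 °C, slow addition of 16
Reagents that add atoms: none
Why: Acid-promoted loss of water gives ortho-quinone methide 17, which should be trapped in a Friedel–Crafts alkylation by C8 of 15, its only free ring carbon and more nucleophilic than C6 of 16.

**Compound list**
1 | methyl 2,4,6-trihydroxybenzoate | COC(=O)c1c(O)cc(O)cc1O | starting material
2 | methyl 2,6-dihydroxy-4-methoxybenzoate | COC(=O)c1c(O)cc(OC)cc1O | intermediate
3 | (S)-2-amino-1-phenylethanol | NC[C@@H](O)c1ccccc1 | starting material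
4 | tert-butyl N-[(2S)-2-hydroxy-2-phenylethyl]carbamate | CC(C)(C)OC(=O)NC[C@@H](O)c1ccccc1 | intermediate
5 | methyl 2-[(1R)-2-[(tert-butoxycarbonyl)amino]-1-phenylethoxy]-6-hydroxy-4-methoxybenzoate | CC(C)(C)OC(=O)NC[C@@H](c1ccccc1)Oc1cc(OC)cc(O)c1C(=O)OC | intermediate
6 | methyl 2-[(1R)-2-amino-1-phenylethoxy]-6-hydroxy-4-methoxybenzoate | NC[C@@H](c1ccccc1)Oc1cc(OC)cc(O)c1C(=O)OC | intermediate
7 | methyl (2R)-8-hydroxy-6-methoxy-2-phenyl-2,3,4,5-tetrahydro-1,4-benzoxazepine-9-carboxylate | COc1cc(O)c(C(=O)OC)c2c1CNC[C@@H](c1ccccc1)O2 | intermediate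
8 | isodiazene (1,1-diazene) of 7, N4 bearing a terminal nitrogen | COc1cc(O)c(C(=O)OC)c2c1C[N+](=[N-])C[C@@H](c1ccccc1)O2 | intermediate
9 | methyl (2S)-7-hydroxy-5-methoxy-2-phenyl-3,4-dihydro-2H-chromene-8-carboxylate | COc1cc(O)c(C(=O)OC)c2c1CC[C@@H](c1ccccc1)O2 | intermediate
10 | methyl (2S)-6-[(dimethylamino)methyl]-7-hydroxy-5-methoxy-2-phenyl-3,4-dihydro-2H-chromene-8-carboxylate | COc1c(CN(C)C)c(O)c(C(=O)OC)c2c1CC[C@@H](c1ccccc1)O2 | intermediate
11 | trimethylammonium iodide (methiodide) of 10 | COc1c(C[N+](C)(C)C)c(O)c(C(=O)OC)c2c1CC[C@@H](c1ccccc1)O2.[I-] | intermediate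
12 | methyl (2S)-5-methoxy-6-methylidene-7-oxo-2-phenyl-3,4,6,7-tetrahydro-2H-chromene-8-carboxylate (ortho-quinone methide) | COC1=C2CC[C@@H](c3ccccc3)OC2=C(C(=O)OC)C(=O)C1=C | intermediate
13 | methyl (2S)-7-hydroxy-5-methoxy-6-methyl-2-phenyl-3,4-dihydro-2H-chromene-8-carboxylate | COc1c(C)c(O)c(C(=O)OC)c2c1CC[C@@H](c1ccccc1)O2 | intermediate
14 | (2S)-7-hydroxy-5-methoxy-6-methyl-2-phenyl-3,4-dihydro-2H-chromene-8-carboxylic acid | COc1c(C)c(O)c(C(=O)O)c2c1CC[C@@H](c1ccccc1)O2 | intermediate
15 | (2S)-5-methoxy-6-methyl-2-phenyl-3,4-dihydro-2H-chromen-7-ol | COc1c(C)c(O)cc2c1CC[C@@H](c1ccccc1)O2 | intermediate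
16 | (2S)-8-(hydroxymethyl)-5-methoxy-2-phenyl-3,4-dihydro-2H-chromen-7-ol | COc1cc(O)c(CO)c2c1CC[C@@H](c1ccccc1)O2 | intermediate
17 | (2S)-5-methoxy-8-methylidene-2-phenyl-3,4-dihydro-2H-chromen-7(8H)-one (ortho-quinone methide) | COC1=CC(=O)C(=C)C2=C1CC[C@@H](c1ccccc1)O2 | intermediate
18 | (2S)-8-{[(2S)-7-hydroxy-5-methoxy-6-methyl-2-phenyl-3,4-dihydro-2H-chromen-8-yl]methyl}-5-methoxy-2-phenyl-3,4-dihydro-2H-chromen-7-ol | COc1cc(O)c(Cc2c(O)c(C)c(OC)c3c2O[C@H](c2ccccc2)CC3)c2c1CC[C@@H](c1ccccc1)O2 | target

**Count and risks**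
Total steps: 10. Longest linear sequence: 8 steps (1, 3, 4, 5, 6, 7, 8, 10).

Most likely to fail:

1. Step 5. The biradical may disproportionate to a ring-opened enol ether, isodiazene 8 may fragment ionically through a para-quinone methide, or N-amination may be slow next to the free phenol. The fallback sets out from 2 and comes back at 9. Mitsunobu etherification of 2 with (R)-3-chloro-1-phenylpropan-1-ol should give methyl 2-[(1S)-3-chloro-1-phenylpropoxy]-6-hydroxy-4-methoxybenzoate F1. NaI and K2CO3 in DMF at 80 °C should then close the pyran ring directly by intramolecular C-alkylation para to the phenoxide (Ar2-6 participation; O-alkylation is out of reach), giving 9 without a ring contraction.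

2. Step 4. Intermolecular aminomethylation at the carbon between OMe and OH may give oligomers, or an aminal may form without ring closure. The fallback sets out from 6 and comes back at 7. 2-Nitrobenzenesulfonyl chloride and Et3N should give methyl 2-hydroxy-4-methoxy-6-[(1R)-2-{[(2-nitrophenyl)sulfonyl]amino}-1-phenylethoxy]benzoate F2. Paraformaldehyde in CF3CO2H should close the ring through the more electrophilic N-sulfonyliminium ion (sulfonamide Pictet–Spengler) to methyl (2R)-8-hydroxy-6-methoxy-4-[(2-nitrophenyl)sulfonyl]-2-phenyl-2,3,4,5-tetrahydro-1,4-benzoxazepine-9-carboxylate F3. PhSH and K2CO3 in DMF then remove the sulfonyl group to give 7.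

3. Step 10. Ortho-quinone methide 17 may be trapped by C6 of a second molecule of 16 (self-condensation), and the product may be alkylated again. The fallback sets out from 16 and comes back at 18. MnO2 in CH2Cl2 should oxidise 16 to (2S)-7-hydroxy-5-methoxy-2-phenyl-3,4-dihydro-2H-chromene-8-carbaldehyde F4, whose ring is deactivated and which cannot form a quinone methide. CF3CO2H and Et3SiH with 15 should then give 18 by reductive Friedel–Crafts alkylation.

Further compounds
F1 | step 5 | methyl 2-[(1S)-3-chloro-1-phenylpropoxy]-6-hydroxy-4-methoxybenzoate | ClCC[C@@H](c1ccccc1)Oc1cc(OC)cc(O)c1C(=O)OC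
F2 | step 4 | methyl 2-hydroxy-4-methoxy-6-[(1R)-2-{[(2-nitrophenyl)sulfonyl]amino}-1-phenylethoxy]benzoate | O=[N+]([O-])c1ccccc1S(=O)(=O)NC[C@@H](c1ccccc1)Oc1cc(OC)cc(O)c1C(=O)OC
F3 | step 4 | methyl (2R)-8-hydroxy-6-methoxy-4-[(2-nitrophenyl)sulfonyl]-2-phenyl-2,3,4,5-tetrahydro-1,4-benzoxazepine-9-carboxylate | COc1cc(O)c(C(=O)OC)c2c1CN(C[C@@H](c1ccccc1)O2)S(=O)(=O)c1ccccc1[N+](=O)[O-]
F4 | step 10 | (2S)-7-hydroxy-5-methoxy-2-phenyl-3,4-dihydro-2H-chromene-8-carbaldehyde | COc1cc(O)c(C=O)c2c1CC[C@@H](c1ccccc1)O2
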